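**Retrosynthetic overview**
1. Manuifolin E ⇐ tris-silyl isoflavan 17 ⇐ C2 acetal 16. The strategy rests on the pyran ring (O1, C2, C3, C4, C4a, C8a), which is cut into the ring-A o-quinone methide 15 (O1=C8a–C4a=C4) and the two-carbon enol ether 13 (C2=C3) that carries ring B on C3.
2. The [4+2] union forms C3–C4 and O1–C2, closes the only new ring and sets the single stereocentre C3 under control of a (1R,2S)-2-phenylcyclohexyl group on the C2 oxygen; the C2 acetal is then reduced to CH2.
3. Both halves come from one aldehyde 7: 2,4-dihydroxybenzaldehyde is prenylated on O4, silylated on O2 (a free, chelated 2-OH would send the allyl group to C3) and rearranged (Claisen) so that the 1,1-dimethylallyl group lands on C5.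
4. Ring-A branch: 7 → free 2-OH → benzylic alcohol → O-Boc carbonate 10 (quinone methide precursor). Ring-B branch: 7 → E vinyl iodide → copper-catalysed etherification with the auxiliary alcohol → 13, with defined E geometry.
5. Ring order: rings A and B are bought; the pyran ring is closed in step 10, followed by acetal reduction and desilylation.

Key step: step 10

Assumption: the E enol ether should react as its s-trans rotamer on the face remote from the phenyl group; by that model the (1R,2S)-2-phenylcyclohexyl ether leads to 3R. If the sense proved opposite, the equally available (1S,2R) alcohol would be used in step 9 with nothing else changed.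

**Route**

Step 1
Reactants: 1 2,4-dihydroxybenzaldehyde; 2 prenyl bromide (1-bromo-3-methylbut-2-ene)
Product: 3 2-hydroxy-4-[(3-methylbut-2-en-1-yl)oxy]benzaldehyde
Conditions: K2CO3 (1.05 equiv), acetone, 45 °C
Reagents that add atoms: none
Why: Williamson etherification; the 4-OH is the more acidic, unchelated phenol, whereas the 2-OH is hydrogen-bonded to the formyl group, so one equivalent of weak base should alkylate O4 only.

Step 2
Reactants: 3 2-hydroxy-4-[(3-methylbut-2-en-1-yl)oxy]benzaldehyde
Product: 4 2-[(tert-butyldimethylsilyl)oxy]-4-[(3-methylbut-2-en-1-yl)oxy]benzaldehyde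
Conditions: TBSCl, imidazole, DMF, rt
Reagents that add atoms: tert-butyldimethylsilyl chloride, CC(C)(C)[Si](C)(C)Cl
Why: Imidazole-promoted silyl ether formation; capping O2 breaks the OH···O=C chelate that would direct the coming allyl shift to C3, and the bulky silyl group shields C3 further.

Step 3
Reactants: 4 2-[(tert-butyldimethylsilyl)oxy]-4-[(3-methylbut-2-en-1-yl)oxy]benzaldehyde
Product: 6 2-[(tert-butyldimethylsilyl)oxy]-4-hydroxy-5-(2-methylbut-3-en-2-yl)benzaldehyde, via ortho-dienone 5 (not isolated)
Conditions: PhNEt2, 190 °C, Ar, sealed tube, stopped at full conversion of 4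
Reagents that add atoms: none
Why: Aromatic Claisen rearrangement; the concerted [3,3] shift inverts the allyl unit, so the prenyl ether delivers the 1,1-dimethylallyl group to an ortho carbon, and with O2 silylated the open C5 (para to O2) should be preferred over C3, which lies between two oxygen substituents, before dienone 5 tautomerises to phenol 6 in the basic solvent.

Step 4
Reactants: 6 2-[(tert-butyldimethylsilyl)oxy]-4-hydroxy-5-(2-methylbut-3-en-2-yl)benzaldehyde
Product: 7 2,4-bis[(tert-butyldimethylsilyl)oxy]-5-(2-methylbut-3-en-2-yl)benzaldehyde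
Conditions: TBSCl, imidazole, DMF, 45 °C
Reagents that add atoms: tert-butyldimethylsilyl chloride, CC(C)(C)[Si](C)(C)Cl
Why: Silylation of the hindered 4-OH gives the intermediate common to both rings and removes the free phenol that could cyclise onto the neighbouring allyl group; any silyl scrambling from step 3 converges here.

Step 5
Reactants: 7 2,4-bis[(tert-butyldimethylsilyl)oxy]-5-(2-methylbut-3-en-2-yl)benzaldehyde
Product: 8 4-[(tert-butyldimethylsilyl)oxy]-2-hydroxy-5-(2-methylbut-3-en-2-yl)benzaldehyde
Conditions: K2CO3 (0.2 equiv), MeOH/THF, 0 °C, then aq NH4Cl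
Reagents that add atoms: none
Why: Base-catalysed methanolysis of an aryl silyl ether; the O2 silyl ether next to the formyl group is open and its phenoxide is chelation-stabilised, the O4 silyl ether is buried beside the quaternary carbon, and once O2 is a phenoxide the ring is too electron-rich to release the second silyl group at 0 °C.

Step 6
Reactants: 8 4-[(tert-butyldimethylsilyl)oxy]-2-hydroxy-5-(2-methylbut-3-en-2-yl)benzaldehyde
Product: 9 5-[(tert-butyldimethylsilyl)oxy]-2-(hydroxymethyl)-4-(2-methylbut-3-en-2-yl)phenol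
Conditions: NaBH4, THF/EtOH, 0 °C, then pH 7 buffer
Reagents that add atoms: none
Why: Borohydride reduction of the aldehyde to the benzylic alcohol; the salicyl alcohol is kept cold and neutral because acid or heat would expel water to a quinone methide, and the isolated alkene is inert to borohydride.

Step 7
Reactants: 9 5-[(tert-butyldimethylsilyl)oxy]-2-(hydroxymethyl)-4-(2-methylbut-3-en-2-yl)phenol
Product: 10 tert-butyl 5-[(tert-butyldimethylsilyl)oxy]-2-(hydroxymethyl)-4-(2-methylbut-3-en-2-yl)phenyl carbonate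
Conditions: Boc2O (1.05 equiv), iPr2NEt, DMAP (5 mol %), CH2Cl2, −20 °C, then cold dilute citric acid wash
Reagents that add atoms: di-tert-butyl dicarbonate, CC(C)(C)OC(=O)OC(=O)OC(C)(C)C
Why: DMAP-catalysed O-acylation; the phenol is far more acidic than the benzylic alcohol and should take up the single equivalent of Boc2O, while the amine base is too weak to form the benzylic alkoxide that would trigger carbonate transfer.

Step 8
Reactants: 7 2,4-bis[(tert-butyldimethylsilyl)oxy]-5-(2-methylbut-3-en-2-yl)benzaldehyde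
Product: 11 1-[(E)-2-iodoethenyl]-2,4-bis[(tert-butyldimethylsilyl)oxy]-5-(2-methylbut-3-en-2-yl)benzene
Conditions: CrCl2 (6 equiv), CHI3 (2 equiv), THF/1,4-dioxane, 0 °C → rt
Reagents that add atoms: iodoform, IC(I)I
Why: Takai olefination; the geminal dichromium species formed from CHI3 and CrCl2 adds to the aldehyde and eliminates with the aryl group and iodine anti, which should give the E vinyl iodide selectively, silyl ethers and the isolated alkene being inert.

Step 9
Reactants: 11 1-[(E)-2-iodoethenyl]-2,4-bis[(tert-butyldimethylsilyl)oxy]-5-(2-methylbut-3-en-2-yl)benzene; 12 (1R,2S)-2-phenylcyclohexan-1-ol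
Product: 13 1-[(E)-2-{[(1R,2S)-2-phenylcyclohexyl]oxy}ethenyl]-2,4-bis[(tert-butyldimethylsilyl)oxy]-5-(2-methylbut-3-en-2-yl)benzene
Conditions: CuI (10 mol %), 3,4,7,8-tetramethyl-1,10-phenanthroline (20 mol %), Cs2CO3, PhMe, 80 °C; chromatography on Et3N-treated silica
Reagents that add atoms: none
Why: Ullmann-type copper-catalysed C–O coupling of a vinyl iodide with an alcohol, which proceeds with retention of alkene geometry, so the E iodide should give the E enol ether; carbonate suspended in toluene should spare the aryl silyl ethers.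

Step 10
Reactants: 10 tert-butyl 5-[(tert-butyldimethylsilyl)oxy]-2-(hydroxymethyl)-4-(2-methylbut-3-en-2-yl)phenyl carbonate (1.5 equiv); 13 1-[(E)-2-{[(1R,2S)-2-phenylcyclohexyl]oxy}ethenyl]-2,4-bis[(tert-butyldimethylsilyl)oxy]-5-(2-methylbut-3-en-2-yl)benzene
Product: 16 (2S,3R)-3-{2,4-bis[(tert-butyldimethylsilyl)oxy]-5-(2-methylbut-3-en-2-yl)phenyl}-7-[(tert-butyldimethylsilyl)oxy]-6-(2-methylbut-3-en-2-yl)-2-{[(1R,2S)-2-phenylcyclohexyl]oxy}chromane (2,3-trans), via phenoxide carbonate 14 (not isolated), via quinone methide 15 (not isolated)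
Conditions: t-BuMgCl (1.05 equiv per 10, slow addition), PhMe, −78 °C → rt
Reagents that add atoms: none
Why: t-BuMgCl deprotonates the benzylic alcohol of 10, the alkoxide takes the Boc group from the neighbouring phenol oxygen through a six-membered transition state to give phenoxide 14, and 14 expels tert-butyl carbonate by 1,4-elimination to release the o-quinone methide 15 at low temperature. 15 is an electron-poor 1-oxadiene (O1=C8a–C4a=C4) and should be trapped by the electron-rich enol ether 13 in an inverse-electron-demand hetero-Diels–Alder reaction, the closest known type being the Grignard-triggered o-quinone methide cycloaddition with 2-phenylcyclohexyl vinyl ethers and with 2-aryl enol ethers. The pyran ring is closed by this intermolecular [4+2] cycloaddition, in which C4 bonds to the nucleophilic aryl-bearing carbon (C3) and O1 to the oxygen-bearing carbon (C2), as the polarisation of both partners dictates. C2 and C3 are formed together by suprafacial addition to the E alkene, which fixes them trans (C4 is unsubstituted, so endo or exo approach has no stereochemical consequence), and the absolute sense comes from the auxiliary: in the s-trans rotamer, with the carbinol C–H eclipsing the O–vinyl bond, the phenyl group covers one face of the enol ether and the diene adds to the other, which for the (1R,2S) ether should give 2S,3R. The step needs regio-, facial and chemoselectivity (cycloaddition before the quinone methide oligomerises): the first is secured by the enol ether oxygen, the second by the phenyl shield, and the third by generating 15 slowly at −78 °C in the presence of 13, whose silyl ethers and alkenes are inert to the hindered Grignard reagent. The product is a configurationally stable acetal, so C3 is carried unchanged into the reduction.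

Step 11
Reactants: 16 (2S,3R)-trans acetal
Product: 17 (3R)-3-{2,4-bis[(tert-butyldimethylsilyl)oxy]-5-(2-methylbut-3-en-2-yl)phenyl}-7-[(tert-butyldimethylsilyl)oxy]-6-(2-methylbut-3-en-2-yl)chromane
Conditions: Et3SiH (5 equiv), then BF3·OEt2 (1.5 equiv), CH2Cl2, −78 → −40 °C; aq NaHCO3
Reagents that add atoms: none
Why: Ionic reduction of an acetal (Lewis-acid ionisation to the C2 oxocarbenium ion, then hydride transfer from the silane); with the silane in excess before BF3·OEt2 is added at −78 °C the cation should be reduced faster than it can lose the C3 proton, so C3 keeps its configuration, C2 becomes CH2 and alcohol 12 is released for reuse.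

Step 12
Reactants: 17 (3R)-tris-silyl isoflavan
Product: 18 manuifolin E, 4-[(3R)-7-hydroxy-6-(2-methylbut-3-en-2-yl)chroman-3-yl]-6-(2-methylbut-3-en-2-yl)benzene-1,3-diol
Conditions: TBAF (3.5 equiv), AcOH (3.5 equiv), THF, 0 °C
Reagents that add atoms: none
Why: Fluoride-induced cleavage of the three aryl silyl ethers; acetic acid buffering keeps the electron-rich phenols protonated, and the near-neutral medium should leave the ortho 1,1-dimethylallyl phenols uncyclised and C3 untouched.

**Compound list**
1 | 2,4-dihydroxybenzaldehyde | O=Cc1ccc(O)cc1O | starting material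
2 | prenyl bromide | CC(C)=CCBr | starting material
3 | 2-hydroxy-4-[(3-methylbut-2-en-1-yl)oxy]benzaldehyde | O=Cc1ccc(OCC=C(C)C)cc1O | intermediate
4 | 2-[(tert-butyldimethylsilyl)oxy]-4-[(3-methylbut-2-en-1-yl)oxy]benzaldehyde | O=Cc1ccc(OCC=C(C)C)cc1O[Si](C)(C)C(C)(C)C | intermediate
5 | 3-[(tert-butyldimethylsilyl)oxy]-4-formyl-6-(2-methylbut-3-en-2-yl)cyclohexa-2,4-dien-1-one (ortho-dienone, not isolated) | O=CC1=CC(C(C)(C)C=C)C(=O)C=C1O[Si](C)(C)C(C)(C)C | intermediate
6 | 2-[(tert-butyldimethylsilyl)oxy]-4-hydroxy-5-(2-methylbut-3-en-2-yl)benzaldehyde | O=Cc1cc(C(C)(C)C=C)c(O)cc1O[Si](C)(C)C(C)(C)C | intermediate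
7 | 2,4-bis[(tert-butyldimethylsilyl)oxy]-5-(2-methylbut-3-en-2-yl)benzaldehyde | O=Cc1cc(C(C)(C)C=C)c(O[Si](C)(C)C(C)(C)C)cc1O[Si](C)(C)C(C)(C)C | intermediate
8 | 4-[(tert-butyldimethylsilyl)oxy]-2-hydroxy-5-(2-methylbut-3-en-2-yl)benzaldehyde | O=Cc1cc(C(C)(C)C=C)c(O[Si](C)(C)C(C)(C)C)cc1O | intermediate
9 | 5-[(tert-butyldimethylsilyl)oxy]-2-(hydroxymethyl)-4-(2-methylbut-3-en-2-yl)phenol | OCc1cc(C(C)(C)C=C)c(O[Si](C)(C)C(C)(C)C)cc1O | intermediate
10 | tert-butyl 5-[(tert-butyldimethylsilyl)oxy]-2-(hydroxymethyl)-4-(2-methylbut-3-en-2-yl)phenyl carbonate | OCc1cc(C(C)(C)C=C)c(O[Si](C)(C)C(C)(C)C)cc1OC(=O)OC(C)(C)C | intermediate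
11 | 1-[(E)-2-iodoethenyl]-2,4-bis[(tert-butyldimethylsilyl)oxy]-5-(2-methylbut-3-en-2-yl)benzene | C=CC(C)(C)c1cc(/C=C/I)c(O[Si](C)(C)C(C)(C)C)cc1O[Si](C)(C)C(C)(C)C | intermediate
12 | (1R,2S)-2-phenylcyclohexan-1-ol (trans) | O[C@@H]1CCCC[C@H]1c1ccccc1 | starting material
13 | 1-[(E)-2-{[(1R,2S)-2-phenylcyclohexyl]oxy}ethenyl]-2,4-bis[(tert-butyldimethylsilyl)oxy]-5-(2-methylbut-3-en-2-yl)benzene | C=CC(C)(C)c1cc(/C=C/O[C@@H]2CCCC[C@H]2c2ccccc2)c(O[Si](C)(C)C(C)(C)C)cc1O[Si](C)(C)C(C)(C)C | intermediate
14 | chloromagnesium 2-{[(tert-butoxycarbonyl)oxy]methyl}-5-[(tert-butyldimethylsilyl)oxy]-4-(2-methylbut-3-en-2-yl)phenoxide (not isolated) | CC(C)(C)OC(=O)OCc1cc(C(C)(C)C=C)c(O[Si](C)(C)C(C)(C)C)cc1O[Mg]Cl | intermediate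
15 | 3-[(tert-butyldimethylsilyl)oxy]-6-methylidene-4-(2-methylbut-3-en-2-yl)cyclohexa-2,4-dien-1-one (o-quinone methide, not isolated) | C=C1C=C(C(C)(C)C=C)C(O[Si](C)(C)C(C)(C)C)=CC1=O | intermediate
16 | (2S,3R)-3-{2,4-bis[(tert-butyldimethylsilyl)oxy]-5-(2-methylbut-3-en-2-yl)phenyl}-7-[(tert-butyldimethylsilyl)oxy]-6-(2-methylbut-3-en-2-yl)-2-{[(1R,2S)-2-phenylcyclohexyl]oxy}chromane | C=CC(C)(C)c1cc2c(cc1O[Si](C)(C)C(C)(C)C)O[C@H](O[C@@H]1CCCC[C@H]1c1ccccc1)[C@@H](c1cc(C(C)(C)C=C)c(O[Si](C)(C)C(C)(C)C)cc1O[Si](C)(C)C(C)(C)C)C2 | intermediate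
17 | (3R)-3-{2,4-bis[(tert-butyldimethylsilyl)oxy]-5-(2-methylbut-3-en-2-yl)phenyl}-7-[(tert-butyldimethylsilyl)oxy]-6-(2-methylbut-3-en-2-yl)chromane | C=CC(C)(C)c1cc2c(cc1O[Si](C)(C)C(C)(C)C)OC[C@@H](c1cc(C(C)(C)C=C)c(O[Si](C)(C)C(C)(C)C)cc1O[Si](C)(C)C(C)(C)C)C2 | intermediate
18 | manuifolin E | C=CC(C)(C)c1cc2c(cc1O)OC[C@@H](c1cc(C(C)(C)C=C)c(O)cc1O)C2 | target

**Totals**
Total steps: 12. Longest linear sequence: 10 (steps 1–7, 10, 11, 12).

**Steps most likely to fail**

Step 10. Facial discrimination may be poor, because the E enol ether can also react through its s-cis rotamer, which offers the opposite face of C3; trapping may also be slow enough for the quinone methide to oligomerise. Fallback, from 7 back to 17: aldehyde 7 is converted by Stork–Zhao olefination ((iodomethyl)triphenylphosphonium iodide, NaN(SiMe3)2, THF, −78 °C) into the Z vinyl iodide F1. F1 is coupled under the conditions of step 9 with (1S,2R)-2-phenylcyclohexan-1-ol to give the Z enol ether F2. A Z enol ether can populate only the s-trans rotamer, so a single face is open. By the same shielding model, cycloaddition with 15 (generated from 10 as in step 10) should give the cis acetal F3 (2R,3R). Reduction as in step 11 erases C2 and should give 17.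

Step 9. The C–O coupling may stall with the hindered secondary alcohol, and the warm carbonate base may strip aryl silyl groups. Fallback, from 7 back to 13: boron-Takai olefination of 7 (CrCl2, LiI, 2-(dichloromethyl)-4,4,5,5-tetramethyl-1,3,2-dioxaborolane, THF) should give the E vinylboronate F4. Oxidative Chan–Lam-type coupling of F4 with excess 12 (Cu(OAc)2, Et3N, CH2Cl2, air, rt) forms the C–O bond with retention of geometry at room temperature without carbonate base and should give 13; unreacted 12 is recovered.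

Step 3. The rearrangement may be diverted at 190 °C by loss of the prenyl group, onward abnormal Claisen rearrangement of the product phenol, or silyl transfer that restores the chelate and opens the C3 pathway. Fallback, from 3 back to 7: 3 is protected as the methoxymethyl ether F5 (MOMCl, iPr2NEt, CH2Cl2). F5 is rearranged under water-accelerated conditions (EtOH/H2O 4:1, 130 °C, sealed tube), which the acetal survives, to the phenol F6. Acid methanolysis (HCl, MeOH, 40 °C) gives the dihydroxy aldehyde F7, and bis-silylation (TBSCl 2.5 equiv, imidazole, DMF) should give 7.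

**Further compounds**
F1 | step 10 | 1-[(Z)-2-iodoethenyl]-2,4-bis[(tert-butyldimethylsilyl)oxy]-5-(2-methylbut-3-en-2-yl)benzene | C=CC(C)(C)c1cc(/C=C\I)c(O[Si](C)(C)C(C)(C)C)cc1O[Si](C)(C)C(C)(C)C
F2 | step 10 | 1-[(Z)-2-{[(1S,2R)-2-phenylcyclohexyl]oxy}ethenyl]-2,4-bis[(tert-butyldimethylsilyl)oxy]-5-(2-methylbut-3-en-2-yl)benzene | C=CC(C)(C)c1cc(/C=C\O[C@H]2CCCC[C@@H]2c2ccccc2)c(O[Si](C)(C)C(C)(C)C)cc1O[Si](C)(C)C(C)(C)C
F3 | step 10 | (2R,3R)-3-{2,4-bis[(tert-butyldimethylsilyl)oxy]-5-(2-methylbut-3-en-2-yl)phenyl}-7-[(tert-butyldimethylsilyl)oxy]-6-(2-methylbut-3-en-2-yl)-2-{[(1S,2R)-2-phenylcyclohexyl]oxy}chromane (2,3-cis) | C=CC(C)(C)c1cc2c(cc1O[Si](C)(C)C(C)(C)C)O[C@@H](O[C@H]1CCCC[C@@H]1c1ccccc1)[C@@H](c1cc(C(C)(C)C=C)c(O[Si](C)(C)C(C)(C)C)cc1O[Si](C)(C)C(C)(C)C)C2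
F4 | step 9 | 2-[(E)-2-{2,4-bis[(tert-butyldimethylsilyl)oxy]-5-(2-methylbut-3-en-2-yl)phenyl}ethenyl]-4,4,5,5-tetramethyl-1,3,2-dioxaborolane | C=CC(C)(C)c1cc(/C=C/B2OC(C)(C)C(C)(C)O2)c(O[Si](C)(C)C(C)(C)C)cc1O[Si](C)(C)C(C)(C)C
F5 | step 3 | 2-(methoxymethoxy)-4-[(3-methylbut-2-en-1-yl)oxy]benzaldehyde | O=Cc1ccc(OCC=C(C)C)cc1OCOC
F6 | step 3 | 4-hydroxy-2-(methoxymethoxy)-5-(2-methylbut-3-en-2-yl)benzaldehyde | O=Cc1cc(C(C)(C)C=C)c(O)cc1OCOC
F7 | step 3 | 2,4-dihydroxy-5-(2-methylbut-3-en-2-yl)benzaldehyde | O=Cc1cc(C(C)(C)C=C)c(O)cc1O
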